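**Retrosynthetic overview**

1. Numbering: ring A is C1–C6 (C1 = C(CH3)OH, C2 = CHOH, C3 = CH carrying the CH2 arm, C4 = CH–isopropenyl); ring B is C1'–C6' (C1' = CH on the linker carbon, C4' = C(CH3)OH, C5' = CHBr, syn to the OH). Late disconnections: C=CH2 from a linker ketone (Wittig); C1' by base equilibration α to that ketone; C4'–CH3 by CH3MgBr on an α-bromoketone; C5'–Br by enamine-catalysed enantioselective α-bromination.
2. Ring B comes from a [4+2] cycloaddition of a vinyl ketone (C1'=C2' plus the linker C=O) with a 2-silyloxybutadiene (C3'–C4'(O)–C5'–C6'). The enabling feature is that C4' (oxygenated) lies para to C1', C1' carries a carbon that can be a ketone, and ring B has a local mirror plane through C1' and C4' that only the Br on C5' breaks. The ring can therefore be closed as an achiral 4-acylcyclohexanone; its three stereocentres then follow from one catalyst-controlled bromination and two convergent funnels (methyl addition anti to Br from either chair; equilibration of C1').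
3. The vinyl ketone comes from a Weinreb amide, installed by alkylation at C3 of the α-ketol of limonene-1,2-diol; C2–OH is re-set by hydroxyl-directed reduction.
4. Ring A is the carbocycle of (S)-limonene oxide (C1/C2 by stereoconvergent diaxial hydrolysis) and is never opened. Ring B is the only ring formed and is closed last, in step 7.

Key step: step 7

Assumption: 1 is the commercial (−)-limonene oxide (4S, cis/trans mixture), the bromine donor of step 8 is a known reagent taken as available, and the (4R,5R) catalyst of step 8 is assumed to give the 5'R bromide (its antipode would be used if a model ketone showed the opposite sense).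

**Route**

Step 1
Reactants: 1 (4S)-limonene 1,2-oxide (cis/trans mixture)
Product: 2 (1R,2R,4S)-limonene-1,2-diol
Conditions: H2SO4 (cat.), H2O/THF, 0 °C → rt
Reagents that add atoms: water, O
Why: Acid-catalysed epoxide hydrolysis under the Fürst–Plattner (trans-diaxial opening) rule is stereoconvergent, since the epoxide with oxygen anti to the isopropenyl group should be opened by water at C1 and its diastereomer at C2, each with inversion, so that both give the same diaxial (1R,2R) diol.

Step 2
Reactants: 2 (1R,2R,4S)-limonene-1,2-diol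
Product: 3 (2R,5S)-2-hydroxy-2-methyl-5-(prop-1-en-2-yl)cyclohexan-1-one
Conditions: IBX, DMSO, rt
Reagents that add atoms: none
Why: IBX oxidation of the secondary alcohol of a 1,2-diol should give the α-ketol without C–C cleavage, the tertiary C1–OH being unable to oxidise and the C1 and C4 stereocentres being untouched.

Step 3
Reactants: 3 α-ketol; 4 2-bromo-N-methoxy-N-methylacetamide
Product: 5 keto Weinreb amide (C3 arm trans to isopropenyl)
Conditions: LiN(i-Pr)2 (2.2 equiv), THF, −78 → −20 °C; then 4, DMPU, −78 → −20 °C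
Reagents that add atoms: 4 2-bromo-N-methoxy-N-methylacetamide, O=C(CBr)N(C)OC
Why: SN2 alkylation of the alkoxide–enolate dianion should occur only at C3 (C1 is quaternary) and anti to the neighbouring C4 isopropenyl group, giving the trans (3R) product, which is also the thermodynamic diequatorial epimer of this enolisable centre.

Step 4
Reactants: 5 keto Weinreb amide
Product: 6 trans-diaxial diol Weinreb amide
Conditions: (CH3)4NBH(OAc)3, CH3CN/AcOH, −30 → 0 °C
Reagents that add atoms: none
Why: Hydroxyl-directed reduction (Evans–Saksena type): the triacetoxyborohydride should exchange onto the axial C1–OH and deliver hydride intramolecularly to the same face of the C2 carbonyl, setting C2–OH anti to C1–OH (2R), while the amide and alkene are not reduced.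

Step 5
Reactants: 6 diol Weinreb amide
Product: 7 bis(triethylsilyl) ether Weinreb amide
Conditions: Et3SiOTf, 2,6-lutidine, CH2Cl2, −78 → 0 °C
Reagents that add atoms: triethylsilyl trifluoromethanesulfonate, CC[Si](CC)(CC)OS(=O)(=O)C(F)(F)F
Why: Silyl triflate silylation should cap both the secondary and the hindered tertiary alcohol, and is run at once so that the γ-hydroxy amide cannot lactonise; no stereocentre is touched.

Step 6
Reactants: 7 bis-silyl Weinreb amide; 8 vinylmagnesium bromide
Product: 9 vinyl ketone (dienophile)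
Conditions: CH2=CHMgBr, THF, −20 → 0 °C; inverse quench into cold aq. NH4Cl
Reagents that add atoms: 8 vinylmagnesium bromide, C=C[Mg]Br
Why: Weinreb ketone synthesis: the chelated tetrahedral intermediate should prevent over-addition, and the cold inverse quench limits conjugate addition of the liberated amine to the enone.

Step 7
Reactants: 9 vinyl ketone; 10 2-(trimethylsilyloxy)buta-1,3-diene
Product: 12 4-acylcyclohexanone (ring B closed), via trimethylsilyl enol ether 11 (not isolated)
Conditions: 10 (4 equiv), BHT (cat.), toluene, 110 °C, sealed tube; then AcOH/H2O/THF, 0 °C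
Reagents that add atoms: 10 2-(trimethylsilyloxy)buta-1,3-diene, C=CC(=C)O[Si](C)(C)C
Why: The step is a thermal, concerted asynchronous [4+2] cycloaddition of normal electron demand between the electron-rich diene 10 and the enone 9, the long-established Diels–Alder reaction of 2-silyloxybutadienes with alkyl vinyl ketones. Ring B is closed in the intermolecular cycloaddition mode: C1'–C6' and C2'–C3' form suprafacially in one event, giving the six-membered carbocycle and no other ring. The regioselectivity that is needed is para (C4'–O across the ring from C1'); it is secured by the silyloxy donor on C4', which makes the adjacent diene terminus C3' the nucleophile that bonds to the β-carbon (C2') of the enone. Chemoselectivity is secured because the vinyl ketone is the only activated 2π component; the isopropenyl group and the silyl ethers should be inert at 110 °C without a Lewis acid, and excess diene should outrun enone dimerisation. The one new stereocentre, C1' of 11, forms without control because ring A is too remote, and this is accepted by design: hydrolysis of the enol ether to 12 restores the local mirror plane through C1' and C4', so C1' ceases to be a stereocentre and is set later by equilibration (step 10). In one operation the step therefore joins the ring A fragment to a four-carbon diene, builds all six carbons of ring B and places the C4' oxygen that the bromination and the methyl addition need.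

Step 8
Reactants: 12 4-acylcyclohexanone
Product: 13 (2R)-2-bromo-4-acylcyclohexanone (5'R; both C1' epimers)
Conditions: (4R,5R)-4,5-diphenylimidazolidine (20 mol %), PhCO2H (20 mol %), 4,4-dibromo-2,6-di-tert-butylcyclohexa-2,5-dien-1-one (1.05 equiv), THF, −30 °C; cold work-up, used at once
Reagents that add atoms: 4,4-dibromo-2,6-di-tert-butylcyclohexa-2,5-dien-1-one, O=C1C(C(C)(C)C)=CC(Br)(Br)C=C1C(C)(C)C
Why: Enamine-catalysed enantioselective α-bromination of a cyclohexanone, here a desymmetrisation: the C2-symmetric amine should fix the configuration of the brominated carbon (C5', R) whichever α-carbon or chair reacts, the cis/trans relation to C1' is immaterial because C1' is equilibrated later, and the hindered acyclic linker ketone should not form an enamine.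

Step 9
Reactants: 13 α-bromoketone; 14 methylmagnesium bromide
Product: 15 syn-bromohydrin ketone (4'S,5'R; both C1' epimers)
Conditions: CH3MgBr, Et2O/CH2Cl2, −78 °C; AcOH quench at −78 °C
Reagents that add atoms: 14 methylmagnesium bromide, C[Mg]Br
Why: Grignard 1,2-addition under Cornforth/Felkin–Anh control: both C1' epimers should react through the chair with axial C–Br (Curtin–Hammett) and take the methyl group anti to bromine, so that OH ends syn to Br (4'S) in both, and the α-bromoketone should be far more electrophilic than the hindered linker ketone.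

Step 10
Reactants: 15 syn-bromohydrin ketone (C1' epimers)
Product: 16 (1'R,4'S,5'R) bromohydrin ketone
Conditions: NaOCH3 (0.3 equiv), CH3OH/THF, 0 °C → rt
Reagents that add atoms: none
Why: Thermodynamic epimerisation through the enolate of the linker ketone should funnel both C1' epimers into the isomer with the acyl group, Br and CH3 all equatorial (C1' R); C4' and C5' cannot enolise, the syn-bromohydrin cannot close to an epoxide, and SN2 at the neopentyl-type C5' should be slow.

Step 11
Reactants: 16 bromohydrin ketone; 17 methyltriphenylphosphonium bromide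
Product: 18 bis(triethylsilyl) ether of the target
Conditions: Ph3PCH3Br, KOC(CH3)3 (3 equiv ylide), THF, 0 °C → rt
Reagents that add atoms: 17 methyltriphenylphosphonium bromide (as its ylide), C[P+](c1ccccc1)(c1ccccc1)c1ccccc1.[Br-]
Why: Wittig methylenation of the linker ketone should install the 1,1-disubstituted alkene; any enolisation at C1' under the basic conditions is harmless because the desired configuration is the thermodynamic one.

Step 12
Reactants: 18 bis-silyl ether
Product: 19 target
Conditions: HF·pyridine, THF/pyridine, 0 °C → rt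
Reagents that add atoms: none
Why: Fluoride-mediated desilylation should free the ring A diol without touching a stereocentre; the equatorial bromide has no antiperiplanar hydrogen and the syn-bromohydrin cannot form an epoxide.

**Compound list**

1 | (4S)-limonene 1,2-oxide, cis/trans mixture | C=C(C)[C@H]1CCC2(C)OC2C1 | starting material
2 | (1R,2R,4S)-1-methyl-4-(prop-1-en-2-yl)cyclohexane-1,2-diol | C1[C@@H](C(=C)C)CC[C@@](C)(O)[C@@H]1O | intermediate
3 | (2R,5S)-2-hydroxy-2-methyl-5-(prop-1-en-2-yl)cyclohexan-1-one | C1[C@@H](C(=C)C)CC[C@@](C)(O)C1=O | intermediate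
4 | 2-bromo-N-methoxy-N-methylacetamide | O=C(CBr)N(C)OC | starting material
5 | 2-[(1R,3R,6S)-3-hydroxy-3-methyl-2-oxo-6-(prop-1-en-2-yl)cyclohexyl]-N-methoxy-N-methylacetamide | CON(C)C(=O)C[C@@H]1[C@@H](C(=C)C)CC[C@@](C)(O)C1=O | intermediate
6 | 2-[(1R,2R,3R,6S)-2,3-dihydroxy-3-methyl-6-(prop-1-en-2-yl)cyclohexyl]-N-methoxy-N-methylacetamide | CON(C)C(=O)C[C@@H]1[C@@H](C(=C)C)CC[C@@](C)(O)[C@@H]1O | intermediate
7 | N-methoxy-N-methyl-2-[(1R,2R,3R,6S)-3-methyl-6-(prop-1-en-2-yl)-2,3-bis(triethylsilyloxy)cyclohexyl]acetamide | CON(C)C(=O)C[C@@H]1[C@@H](C(=C)C)CC[C@@](C)(O[Si](CC)(CC)CC)[C@@H]1O[Si](CC)(CC)CC | intermediate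
8 | vinylmagnesium bromide | C=C[Mg]Br | starting material
9 | 1-[(1R,2R,3R,6S)-3-methyl-6-(prop-1-en-2-yl)-2,3-bis(triethylsilyloxy)cyclohexyl]but-3-en-2-one | C=CC(=O)C[C@@H]1[C@@H](C(=C)C)CC[C@@](C)(O[Si](CC)(CC)CC)[C@@H]1O[Si](CC)(CC)CC | intermediate
10 | 2-(trimethylsilyloxy)buta-1,3-diene | C=CC(=C)O[Si](C)(C)C | starting material
11 | 2-[(1R,2R,3R,6S)-3-methyl-6-(prop-1-en-2-yl)-2,3-bis(triethylsilyloxy)cyclohexyl]-1-[4-(trimethylsilyloxy)cyclohex-3-en-1-yl]ethan-1-one, both C1' epimers | C[Si](C)(C)OC1=CCC(CC1)C(=O)C[C@@H]2[C@@H](C(=C)C)CC[C@@](C)(O[Si](CC)(CC)CC)[C@@H]2O[Si](CC)(CC)CC | intermediate (not isolated)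
12 | 4-{2-[(1R,2R,3R,6S)-3-methyl-6-(prop-1-en-2-yl)-2,3-bis(triethylsilyloxy)cyclohexyl]acetyl}cyclohexan-1-one | O=C1CCC(CC1)C(=O)C[C@@H]2[C@@H](C(=C)C)CC[C@@](C)(O[Si](CC)(CC)CC)[C@@H]2O[Si](CC)(CC)CC | intermediate
13 | (2R)-2-bromo-4-{2-[(1R,2R,3R,6S)-3-methyl-6-(prop-1-en-2-yl)-2,3-bis(triethylsilyloxy)cyclohexyl]acetyl}cyclohexan-1-one, both C4 epimers | O=C(C[C@@H]1[C@@H](C(=C)C)CC[C@@](C)(O[Si](CC)(CC)CC)[C@@H]1O[Si](CC)(CC)CC)C1CCC(=O)[C@H](Br)C1 | intermediate
14 | methylmagnesium bromide | C[Mg]Br | starting material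
15 | 1-[(3R,4S)-3-bromo-4-hydroxy-4-methylcyclohexyl]-2-[(1R,2R,3R,6S)-3-methyl-6-(prop-1-en-2-yl)-2,3-bis(triethylsilyloxy)cyclohexyl]ethan-1-one, both C1 epimers of the bromocyclohexyl ring | O=C(C[C@@H]1[C@@H](C(=C)C)CC[C@@](C)(O[Si](CC)(CC)CC)[C@@H]1O[Si](CC)(CC)CC)C1CC[C@](C)(O)[C@H](Br)C1 | intermediate
16 | 1-[(1R,3R,4S)-3-bromo-4-hydroxy-4-methylcyclohexyl]-2-[(1R,2R,3R,6S)-3-methyl-6-(prop-1-en-2-yl)-2,3-bis(triethylsilyloxy)cyclohexyl]ethan-1-one | O=C(C[C@@H]1[C@@H](C(=C)C)CC[C@@](C)(O[Si](CC)(CC)CC)[C@@H]1O[Si](CC)(CC)CC)[C@@H]1CC[C@](C)(O)[C@H](Br)C1 | intermediate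
17 | methyltriphenylphosphonium bromide | C[P+](c1ccccc1)(c1ccccc1)c1ccccc1.[Br-] | starting material
18 | (1S,2R,4R)-2-bromo-1-methyl-4-{3-[(1R,2R,3R,6S)-3-methyl-6-(prop-1-en-2-yl)-2,3-bis(triethylsilyloxy)cyclohexyl]prop-1-en-2-yl}cyclohexan-1-ol | C=C(C[C@@H]1[C@@H](C(=C)C)CC[C@@](C)(O[Si](CC)(CC)CC)[C@@H]1O[Si](CC)(CC)CC)[C@@H]1CC[C@](C)(O)[C@H](Br)C1 | intermediate
19 | (1R,2R,3R,4S)-3-{2-[(1R,3R,4S)-3-bromo-4-hydroxy-4-methylcyclohexyl]prop-2-en-1-yl}-1-methyl-4-(prop-1-en-2-yl)cyclohexane-1,2-diol | C=C(C[C@@H]1[C@@H](C(=C)C)CC[C@@](C)(O)[C@@H]1O)[C@@H]1CC[C@](C)(O)[C@H](Br)C1 | target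

**Summary**

Total step count: 12. Longest linear sequence: 12 steps (from 1).

Steps most likely to fail:

1. Step 8. The enantiofacial control of the enamine bromination may be poor on this substrate, or the C5' configuration may erode by enolisation of the α-bromoketone before it is trapped. Fallback (make the C–O bond first, then substitute with inversion): setting out from 12, D-proline-catalysed α-aminoxylation with nitrosobenzene (DMSO, 0 °C) should give the (2S)-anilinooxy ketone F1; N–O cleavage with Zn/AcOH should give the (2S)-α-hydroxy ketone F2; Appel bromination (PPh3, CBr4, CH2Cl2, 0 °C) with inversion comes back to the route at 13.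

2. Step 9. The Grignard reagent may also add to the linker ketone, or may enolise or debrominate the α-bromoketone instead of adding. Fallback (redox masking of the linker carbonyl): setting out from enol silane 11, taken before hydrolysis, LiAlH4 (Et2O, −78 °C) should reduce the only free ketone, and mild acidic work-up then unveils the ring ketone to give the hydroxy ketone F3. The same enamine bromination should give the bromo hydroxy ketone F4; excess CH3MgBr then meets a single ketone and should give the bromo diol F5; Dess–Martin oxidation of the secondary alcohol comes back to the route at 15.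

3. Step 3. The dianion may be alkylated on oxygen, be quenched by proton transfer from the acidic bromoamide, or react sluggishly. Fallback (monoanion of a silyl ether instead of a dianion): setting out from 3, Et3SiOTf/2,6-lutidine should give the silyl ether F6; LiN(i-Pr)2 then 4 should give the alkylated silyl ether F7; HF·pyridine removes the silyl group and comes back to the route at 5.

**Further compounds**

F1 | step 8 | (2S)-2-(anilinooxy)-4-{2-[(1R,2R,3R,6S)-3-methyl-6-(prop-1-en-2-yl)-2,3-bis(triethylsilyloxy)cyclohexyl]acetyl}cyclohexan-1-one, both C4 epimers | O=C(C[C@@H]1[C@@H](C(=C)C)CC[C@@](C)(O[Si](CC)(CC)CC)[C@@H]1O[Si](CC)(CC)CC)C1CCC(=O)[C@@H](ONc2ccccc2)C1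
F2 | step 8 | (2S)-2-hydroxy-4-{2-[(1R,2R,3R,6S)-3-methyl-6-(prop-1-en-2-yl)-2,3-bis(triethylsilyloxy)cyclohexyl]acetyl}cyclohexan-1-one, both C4 epimers | O=C(C[C@@H]1[C@@H](C(=C)C)CC[C@@](C)(O[Si](CC)(CC)CC)[C@@H]1O[Si](CC)(CC)CC)C1CCC(=O)[C@@H](O)C1
F3 | step 9 | 4-{1-hydroxy-2-[(1R,2R,3R,6S)-3-methyl-6-(prop-1-en-2-yl)-2,3-bis(triethylsilyloxy)cyclohexyl]ethyl}cyclohexan-1-one, both carbinol epimers | O=C1CCC(CC1)C(O)C[C@@H]2[C@@H](C(=C)C)CC[C@@](C)(O[Si](CC)(CC)CC)[C@@H]2O[Si](CC)(CC)CC
F4 | step 9 | (2R)-2-bromo-4-{1-hydroxy-2-[(1R,2R,3R,6S)-3-methyl-6-(prop-1-en-2-yl)-2,3-bis(triethylsilyloxy)cyclohexyl]ethyl}cyclohexan-1-one, epimers at C4 and at the carbinol | OC(C[C@@H]1[C@@H](C(=C)C)CC[C@@](C)(O[Si](CC)(CC)CC)[C@@H]1O[Si](CC)(CC)CC)C1CCC(=O)[C@H](Br)C1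
F5 | step 9 | (1S,2R)-2-bromo-4-{1-hydroxy-2-[(1R,2R,3R,6S)-3-methyl-6-(prop-1-en-2-yl)-2,3-bis(triethylsilyloxy)cyclohexyl]ethyl}-1-methylcyclohexan-1-ol, epimers at C4 and at the carbinol | OC(C[C@@H]1[C@@H](C(=C)C)CC[C@@](C)(O[Si](CC)(CC)CC)[C@@H]1O[Si](CC)(CC)CC)C1CC[C@](C)(O)[C@H](Br)C1
F6 | step 3 | (2R,5S)-2-methyl-5-(prop-1-en-2-yl)-2-(triethylsilyloxy)cyclohexan-1-one | C1[C@@H](C(=C)C)CC[C@@](C)(O[Si](CC)(CC)CC)C1=O
F7 | step 3 | N-methoxy-N-methyl-2-[(1R,3R,6S)-3-methyl-2-oxo-6-(prop-1-en-2-yl)-3-(triethylsilyloxy)cyclohexyl]acetamide | CON(C)C(=O)C[C@@H]1[C@@H](C(=C)C)CC[C@@](C)(O[Si](CC)(CC)CC)C1=O
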